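## Structural features

The target is a heliangolide-type germacranolide: a ten-membered carbocycle (C1–C10) trans-fused at C6–C7 to an α-methylene-γ-butyrolactone (O–C6, C7, C11=C13, C12). The carbocycle carries a trans-configured trisubstituted epoxide at C1–C10, a benzoate at C3, a Z-trisubstituted olefin C4=C5 and an acyloxy group at C8. C6, C7 and C8 are contiguous stereocentres; C3 and C6 flank the Z-olefin in a 1,4-relationship; C1/C10 are remote from both. The side chain is the epoxide of angelic acid, (2R,3R)-2,3-dimethyloxirane-2-carboxylate, with two further stereocentres. Fragile groups are the exocyclic methylene lactone (Michael acceptor, prone to double-bond migration), both epoxides (acid), the allylic C3 and C6 esters, and the glycidic ester. The real difficulty is closing a ten-membered ring that contains a Z-olefin and an epoxide derived from an E-olefin while controlling C6/C7/C8 next to the lactone. The key step uses the fact that C7 is the β-carbon of the lactone and C13 its exocyclic methylene: a C8 acyl radical adding to C7 of a butenolide that carries tin on C13 makes the C7–C8 bond, the ten-membered ring, the C7 stereocentre and C11=C13 in one operation.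

## Logic of the disconnections

36 ⇒ 30 + 34. The C8–O acyl bond is cut. The base- and acid-labile glycidic ester then enters last, and 34 can be made as a single enantiomer on its own. The forward step must acylate a hindered ring hydroxyl without touching the methylene lactone.

30 ⇒ 29. The C8–H bond is cut (C8 back to a ketone). This gives the carbonyl that the ring closure produces. The forward step needs 1,2-reduction in the presence of the conjugated lactone and hydride delivery from the face that carries H7.

29 ⇒ 28. The C7–C8 bond is cut and C13 is reattached to tin. This opens the ten-membered ring and removes C7 as a stereocentre; 28 is an open chain with four stereocentres. The stereocentres of 28 were compared with 36 centre by centre and agree (1R, 3S, 6R, 10R, 4Z). C7 of 29 has the same spatial arrangement as in 36; its descriptor is S only because the C8 ketone outranks C6. The structure of 28 is kept. The improvement is in how it is made and used: 28 is formed in the last step before the closure and is never exposed to base, because the C6–H of the butenolide is acidic and the stannylmethyl enoate is a vinylogous tin enolate. The closure is run at ambient temperature to slow loss of CO. The forward step needs attack at C7 anti to C5 and closure faster than decarbonylation.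

28 ⇒ 27. The C7=C11 double bond is cut (ring-closing metathesis transform). The butenolide becomes an acrylate ester of a vinyl carbinol, and the tin arrives on an acyclic acrylate, where SN2 and SN2' give the same product. The forward step needs a ruthenium carbene that tolerates an allylstannane and a selenoester.

27 ⇒ 26 ⇒ 25. The C8–Se bond and then the O–CH3 bond are cut. The acyl selenide is made from the acid under near-neutral conditions, and the acid is unmasked from a methyl ester. The hydrolysis must discriminate three esters and avoid opening the β,γ-epoxy acid.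

25 ⇒ 19 + 23, and 23 ⇒ 22 ⇒ 21 ⇒ 20. The C6–O acyl bond is cut, then the acrylate is traced to a bromomethyl acrylate through sulfone and stannane. 23 is used as a salt so that no free acid meets the allylstannane.

19 ⇒ 18, and 18 ⇒ 17 ⇒ 16. The C6–C7 bond is cut (vinyl anion plus Z-enal); the aldehyde goes back to a silyl-protected allylic alcohol. This creates C6 by catalyst control on a substrate that already has C3, C1 and C10. The addition must choose the Si face and must not disturb the neighbouring benzoate.

16 ⇒ 15, and 15 ⇒ 14. The two epoxide C–O bonds are cut, then the benzoate. C1 and C10 come from an E-olefin by reagent control. The epoxidation must choose C1=C10 over C4=C5; the Z-geometry and the two allylic oxygens of C4=C5 help.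

14 ⇒ 11 + 12. The C9–C10 bond is cut (alkenyl iodide plus zinc enolate of an acetate). C8 thus arrives at the acid oxidation level and no late oxidation next to the epoxide is needed.

11 ⇒ 9 ⇒ 7. The C10–I and C1–H bonds are cut (hydrometalation of a methyl alkyne), then the C10–C15 bond (alkyne methylation). This fixes the E-geometry of C1=C10 from an alkyne by syn addition.

7 ⇒ 5 + 6. The C2–C3 bond is cut (propargyl anion equivalent plus Z-enal). C3 is created by catalyst control; the addition must occur at the Si face without Z to E drift of the enal.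

5 ⇒ 4 ⇒ 3 ⇒ 1 + 2. The C4=C5 double bond is cut (Z-selective phosphonate olefination), after two redox adjustments at C3. Both partners are commercial and the Z-geometry is set in the first step.

34 ⇒ 33 ⇒ 32 ⇒ 31. The acid is traced through the epoxy alcohol and the allylic alcohol to angelic acid. The olefin geometry of 31 fixes the relative configuration and a tartrate-controlled epoxidation the absolute one.

## Other disconnections considered

Alternative 1: The cut runs through C4–C5 and C1–C10. The 1(10),4-diene of the ten-membered ring is traced to the bicyclo[2.2.0]hexane core of tricycle A3, and A3 to cyclohexenone A1 (C5–C10, carrying C7 and C8) and cyclobutene A2 (C1–C4, carrying C3). In the forward key step the excited enone A1 adds across the olefin of A2 through a 1,4-diradical to give A3. Thermolysis then cleaves C1–C4 and C5–C10 and releases the ring.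
- In its favour: the ring is made from small rings without high dilution and without tin; C7 and C8 are set on a six-membered ring; two C–C bonds form at once. On ring-forming entropy this route is the better of the two.
- Against it here: two chiral partners must combine with the right regio- and facial sense. The stepwise diradical path and the later cycloreversion do not secure 4Z together with 1(10)E. Cope rearrangement of the 1,5-diene to a divinylcyclohexane threatens at the thermolysis temperature.
- Comparison: C6 arrives as a ketone, and the lactone, the methylene group, the epoxide, the benzoate and the C8 ester must all still be made. The chosen plan forms ring, C7 and methylene in one step and ends two steps from the target, so it is shorter after the key step and carries the final C3 and C1/C10 groups through. Its own ring closure is, however, less precedented.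

Alternative 2: The cut is at C8–C9, with C1–C6 reconnected. The ten-membered dienone A5 is traced to the trans-1,2-dialkenylcyclohexenol A4. In the forward key step the potassium alkoxide of A4 (KH, 18-crown-6) undergoes an anionic oxy-Cope rearrangement through a chair. C8–C9 forms, C1–C6 breaks, and the C6 enolate is protonated at C7 to give A5.
- In its favour: a well-tried ring expansion. The Z-olefin C4=C5 comes from the six-membered ring, the E-olefin C1=C10 from the chair, and C8 from the enol-ether geometry. On reliability of ring formation and control of the C1=C10 geometry it is the equal or the better of the chosen plan.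
- Against it here: A4 needs a tetrasubstituted enol-ether alkenyl anion added to a hindered β,γ-unsaturated ketone next to an epimerisable centre. Protonation at C7 is not obviously selective.
- Comparison: A5 still needs C6 reduction, oxidation of C12, introduction of C13, epoxidation, and exchange of the C3 silyl and C8 benzyl-type groups for the two esters. The chosen plan has the benzoate and epoxide in place before ring closure and therefore a much shorter endgame.

Alternative 3: The cut is at O–C6. The saturated lactone A7 is traced to the ring-closed C12 tert-butylamide A6, which has a CH2 at C6. (A7 is written with its C11 methyl group, C13, which an 11,13-dihydro lactone must carry.) In the forward key step A6 is N-iodinated in situ and photolysed. The amidyl radical abstracts the allylic C6–H through a six-membered transition state; the allyl radical is oxidised and trapped by the amide oxygen; hydrolysis of the iminolactone gives A7.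
- In its favour: C6 oxygen is introduced late by C–H functionalisation, and the sensitive butenolide γ-centre is never handled. On that point it is the better of the two.
- Against it here: the ten-membered ring must already exist, so the macrocyclisation problem is only moved. The allyl radical spans C4–C6, so capture at C4 and loss of the Z-geometry compete. The C8–H is also within reach of the amidyl radical. Electrophilic iodine can attack C4=C5.
- Comparison: A7 still lacks C11=C13, and dehydrogenation next to three esters and two epoxides is a hard last step. The chosen plan makes the methylene group in the ring-forming step.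

Key step: step 20

Remark: positions are numbered as in germacrane (C1–C10 ring, C11–C13 lactone carbons, C14 on C4, C15 on C10).
Remark: for the two catalyst-controlled carbonyl additions (steps 4 and 12) the required sense is Si-face attack; the catalyst antipodes named are those expected to deliver that face and would be exchanged for their mirror images if the sense were the opposite.

Step 1
Reactants: 1 2-[(tert-butyldimethylsilyl)oxy]acetaldehyde; 2 methyl 2-[bis(2,2,2-trifluoroethoxy)phosphoryl]propanoate
Product: 3 methyl (2Z)-4-[(tert-butyldimethylsilyl)oxy]-2-methylbut-2-enoate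
Conditions: KN(SiMe3)2, 18-crown-6, THF, −78 °C
Reagents that add atoms: none
Why: Still–Gennari olefination; with the electron-poor phosphonate and a dissociated potassium ion the syn oxaphosphetane eliminates faster than it equilibrates, so the ester and the CH2OSi group end up cis, which sets the Z-geometry of C4=C5.

Step 2
Reactants: 3 methyl (2Z)-4-[(tert-butyldimethylsilyl)oxy]-2-methylbut-2-enoate
Product: 4 (2Z)-4-[(tert-butyldimethylsilyl)oxy]-2-methylbut-2-en-1-ol
Conditions: iBu2AlH, CH2Cl2, −78 °C; Rochelle salt work-up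
Reagents that add atoms: none
Why: 1,2-Reduction of an enoate with iBu2AlH; the double bond and its geometry are untouched.

Step 3
Reactants: 4 (2Z)-4-[(tert-butyldimethylsilyl)oxy]-2-methylbut-2-en-1-ol
Product: 5 (2Z)-4-[(tert-butyldimethylsilyl)oxy]-2-methylbut-2-enal
Conditions: MnO2, CH2Cl2, 0 °C to rt; filtered and used at once
Reagents that add atoms: none
Why: MnO2 oxidises allylic alcohols under neutral heterogeneous conditions, which suits a Z-configured α-methyl enal; immediate use limits Z to E drift.

Step 4
Reactants: 5 (2Z)-4-[(tert-butyldimethylsilyl)oxy]-2-methylbut-2-enal; 6 4,4,5,5-tetramethyl-2-(propa-1,2-dien-1-yl)-1,3,2-dioxaborolane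
Product: 7 (4S,5Z)-7-[(tert-butyldimethylsilyl)oxy]-5-methylhept-5-en-1-yn-4-ol
Conditions: (S)-TRIP [3,3'-bis(2,4,6-triisopropylphenyl)-1,1'-binaphthyl-2,2'-diyl hydrogen phosphate] (cat.), 4 Å MS, toluene, −20 °C
Reagents that add atoms: none
Why: Chiral-phosphoric-acid-catalysed allenylboration (SE2' propargylation) through a six-membered chair in which the phosphate binds the boronate oxygen and the formyl hydrogen; the catalyst is chosen to deliver C2 to the Si face of the aldehyde, which gives the (S)-carbinol (C3 of the target).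

Step 5
Reactants: 7 (4S,5Z)-7-[(tert-butyldimethylsilyl)oxy]-5-methylhept-5-en-1-yn-4-ol
Product: 9 (5S,6Z)-8-[(tert-butyldimethylsilyl)oxy]-6-methyloct-6-en-2-yn-5-ol, via dilithium alkoxide–acetylide 8 (not isolated)
Conditions: n-BuLi (2.1 equiv), THF, −78 °C; MeI, −78 to 0 °C
Reagents that add atoms: iodomethane CI
Why: Alkylation of an alkynol dianion; in THF the lithium acetylide carbon is methylated while the lithium alkoxide stays inert, and the stereocentre is not involved.

Step 6
Reactants: 9 (5S,6Z)-8-[(tert-butyldimethylsilyl)oxy]-6-methyloct-6-en-2-yn-5-ol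
Product: 11 (2E,5S,6Z)-8-[(tert-butyldimethylsilyl)oxy]-2-iodo-6-methylocta-2,6-dien-5-ol, via alkenylzirconocene alkoxide 10 (not isolated)
Conditions: Cp2Zr(H)Cl (2.5 equiv), THF, rt to 40 °C; I2, −78 to 0 °C
Reagents that add atoms: iodine II
Why: Hydrozirconation–iodination; syn addition of Zr–H places zirconium on the less hindered, methyl-bearing alkyne carbon (excess reagent equilibrates the regioisomers) and iodinolysis proceeds with retention, so the methyl group is cis to C2 (E-iodide). One equivalent of the hydride is consumed by the hydroxyl group, and the trisubstituted olefin is inert.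

Step 7
Reactants: 11 (2E,5S,6Z)-8-[(tert-butyldimethylsilyl)oxy]-2-iodo-6-methylocta-2,6-dien-5-ol; 12 methyl bromoacetate
Product: 14 methyl (3E,6S,7Z)-9-[(tert-butyldimethylsilyl)oxy]-6-hydroxy-3,7-dimethylnona-3,7-dienoate, via Reformatsky reagent 13 (not isolated)
Conditions: Zn dust (Me3SiCl-activated), THF, rt; then 11, Pd2(dba)3 (cat.), XPhos, THF, rt
Reagents that add atoms: none
Why: Negishi-type palladium-catalysed coupling of a Reformatsky reagent with an alkenyl iodide, which keeps the olefin geometry; the mild zinc enolate leaves the new β,γ-double bond out of conjugation, and the excess reagent covers the free hydroxyl.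

Step 8
Reactants: 14 methyl (3E,6S,7Z)-9-[(tert-butyldimethylsilyl)oxy]-6-hydroxy-3,7-dimethylnona-3,7-dienoate
Product: 15 methyl (3E,6S,7Z)-6-(benzoyloxy)-9-[(tert-butyldimethylsilyl)oxy]-3,7-dimethylnona-3,7-dienoate
Conditions: BzCl, pyridine, DMAP (cat.), CH2Cl2, 0 °C to rt
Reagents that add atoms: benzoyl chloride O=C(Cl)c1ccccc1
Why: DMAP-catalysed acylation installs the C3 benzoate of the target; the ester also makes the neighbouring C4=C5 olefin electron-poorer for the next step.

Step 9
Reactants: 15 methyl (3E,6S,7Z)-6-(benzoyloxy)-9-[(tert-butyldimethylsilyl)oxy]-3,7-dimethylnona-3,7-dienoate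
Product: 16 methyl 2-[(2R,3R)-3-{(2S,3Z)-2-(benzoyloxy)-5-[(tert-butyldimethylsilyl)oxy]-3-methylpent-3-en-1-yl}-2-methyloxiran-2-yl]acetate
Conditions: D-fructose-derived Shi ketone (0.3 equiv), Oxone (2KHSO5·KHSO4·K2SO4), K2CO3, Bu4NHSO4, MeCN/dimethoxymethane/aq. Na2B4O7 buffer (pH 10.5), 0 °C
Reagents that add atoms: potassium peroxymonosulfate [K+].[O-]S(=O)(=O)OO
Why: Shi asymmetric epoxidation; the dioxirane of the D-fructose-derived ketone attacks E-trisubstituted olefins through a spiro transition state with the facial sense that gives (R,R)-epoxides (as with 1-phenylcyclohexene), here (1R,10R). The Z-configured C4=C5 olefin, flanked by two allylic oxygens, is electron-poorer and a poor steric fit for this catalyst.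

Step 10
Reactants: 16 methyl 2-[(2R,3R)-3-{(2S,3Z)-2-(benzoyloxy)-5-[(tert-butyldimethylsilyl)oxy]-3-methylpent-3-en-1-yl}-2-methyloxiran-2-yl]acetate
Product: 17 methyl 2-[(2R,3R)-3-[(2S,3Z)-2-(benzoyloxy)-5-hydroxy-3-methylpent-3-en-1-yl]-2-methyloxiran-2-yl]acetate
Conditions: HF·pyridine, pyridine, THF, 0 °C
Reagents that add atoms: none
Why: Fluoride cleavage of a primary allylic silyl ether under buffered, slightly acidic conditions; no alkoxide is formed, which avoids 1,4-benzoyl migration and β-elimination of the β,γ-epoxy ester.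

Step 11
Reactants: 17 methyl 2-[(2R,3R)-3-[(2S,3Z)-2-(benzoyloxy)-5-hydroxy-3-methylpent-3-en-1-yl]-2-methyloxiran-2-yl]acetate
Product: 18 methyl 2-[(2R,3R)-3-[(2S,3Z)-2-(benzoyloxy)-3-methyl-5-oxopent-3-en-1-yl]-2-methyloxiran-2-yl]acetate
Conditions: MnO2, CH2Cl2, rt
Reagents that add atoms: none
Why: MnO2 oxidation of the primary allylic alcohol gives the β,β-disubstituted Z-enal without isomerisation; esters, epoxide and benzoate are inert.

Step 12
Reactants: 18 methyl 2-[(2R,3R)-3-[(2S,3Z)-2-(benzoyloxy)-3-methyl-5-oxopent-3-en-1-yl]-2-methyloxiran-2-yl]acetate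
Product: 19 methyl 2-[(2R,3R)-3-[(2S,3Z,5S)-2-(benzoyloxy)-5-hydroxy-3-methylhepta-3,6-dien-1-yl]-2-methyloxiran-2-yl]acetate
Conditions: (CH2=CH)2Zn (salt-free), (−)-MIB [(2S)-3-exo-morpholinoisoborneol] (cat.), toluene/hexane, −10 to 0 °C
Reagents that add atoms: divinylzinc C=C[Zn]C=C
Why: Amino-alcohol-catalysed addition of a vinylzinc to an aldehyde (Oppolzer-type vinylation); the (−)-ligand directs the vinyl group to the Si face, as in its additions to aryl aldehydes, and sets C6 (descriptor S here, R once C7 outranks C5). Organozincs leave the methyl ester, benzoate and epoxide alone, and the zinc alkoxide is a poor acyl acceptor.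

Step 13
Reactants: 20 ethyl 2-(bromomethyl)prop-2-enoate
Product: 21 ethyl 2-[(phenylsulfonyl)methyl]prop-2-enoate
Conditions: PhSO2Na, MeOH, reflux
Reagents that add atoms: sodium benzenesulfinate [Na+].[O-]S(=O)c1ccccc1
Why: Displacement of an activated allylic bromide by sulfinate (SN2 and SN2' give the same product) yields the allyl sulfone.

Step 14
Reactants: 21 ethyl 2-[(phenylsulfonyl)methyl]prop-2-enoate
Product: 22 ethyl 2-[(tributylstannyl)methyl]prop-2-enoate
Conditions: Bu3SnH, AIBN (cat.), benzene, 80 °C
Reagents that add atoms: tributyltin hydride CCCC[SnH](CCCC)CCCC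
Why: Radical SH2' substitution: Bu3Sn• adds to the acrylate terminus and the sulfonyl radical is lost by β-scission, the established route to this allylstannane.

Step 15
Reactants: 22 ethyl 2-[(tributylstannyl)methyl]prop-2-enoate
Product: 23 lithium 2-[(tributylstannyl)methyl]prop-2-enoate
Conditions: LiOH·H2O (1.0 equiv), THF/H2O, 0 °C to rt; evaporated, dried azeotropically with toluene
Reagents that add atoms: lithium hydroxide [Li+].[OH-]
Why: Saponification with one equivalent of hydroxide; the product is kept as its lithium salt so that no free carboxylic acid can protodestannylate the allylstannane.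

Step 16
Reactants: 19 methyl 2-[(2R,3R)-3-[(2S,3Z,5S)-2-(benzoyloxy)-5-hydroxy-3-methylhepta-3,6-dien-1-yl]-2-methyloxiran-2-yl]acetate; 23 lithium 2-[(tributylstannyl)methyl]prop-2-enoate
Product: 25 methyl 2-[(2R,3R)-3-[(2S,3Z,5S)-2-(benzoyloxy)-3-methyl-5-({2-[(tributylstannyl)methyl]prop-2-enoyl}oxy)hepta-3,6-dien-1-yl]-2-methyloxiran-2-yl]acetate, via mixed trichlorobenzoic anhydride 24 (not isolated)
Conditions: 23, 2,4,6-trichlorobenzoyl chloride, THF/toluene, rt; then 19, DMAP, toluene, rt
Reagents that add atoms: none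
Why: Yamaguchi esterification through the mixed anhydride; the medium is never acidic, which suits the allylstannane, and C6 keeps its configuration because its C–O bond is not broken.

Step 17
Reactants: 25 methyl 2-[(2R,3R)-3-[(2S,3Z,5S)-2-(benzoyloxy)-3-methyl-5-({2-[(tributylstannyl)methyl]prop-2-enoyl}oxy)hepta-3,6-dien-1-yl]-2-methyloxiran-2-yl]acetate
Product: 26 2-[(2R,3R)-3-[(2S,3Z,5S)-2-(benzoyloxy)-3-methyl-5-({2-[(tributylstannyl)methyl]prop-2-enoyl}oxy)hepta-3,6-dien-1-yl]-2-methyloxiran-2-yl]acetic acid
Conditions: Me3SnOH, 1,2-dichloroethane, 70 °C; cold aq. KHSO4 work-up to pH 4, used at once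
Reagents that add atoms: trimethyltin hydroxide C[Sn](C)(C)O
Why: Trimethyltin hydroxide hydrolysis; it cleaves unhindered methyl esters and spares hindered secondary esters and enolisable centres, so the benzoate, the acrylate and the β,γ-epoxy ester survive. The weakly acidic work-up prevents lactonisation onto the epoxide.

Step 18
Reactants: 26 2-[(2R,3R)-3-[(2S,3Z,5S)-2-(benzoyloxy)-3-methyl-5-({2-[(tributylstannyl)methyl]prop-2-enoyl}oxy)hepta-3,6-dien-1-yl]-2-methyloxiran-2-yl]acetic acid
Product: 27 Se-phenyl 2-[(2R,3R)-3-[(2S,3Z,5S)-2-(benzoyloxy)-3-methyl-5-({2-[(tributylstannyl)methyl]prop-2-enoyl}oxy)hepta-3,6-dien-1-yl]-2-methyloxiran-2-yl]ethaneselenoate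
Conditions: (PhSe)2, PBu3, CH2Cl2, 0 °C to rt
Reagents that add atoms: diphenyl diselenide c1ccc(cc1)[Se][Se]c1ccccc1
Why: Conversion of a carboxylic acid into a Se-phenyl selenoester through the acyloxyphosphonium salt; near-neutral, and a standard way to acyl-radical precursors that carry enoate acceptors.

Step 19
Reactants: 27 Se-phenyl 2-[(2R,3R)-3-[(2S,3Z,5S)-2-(benzoyloxy)-3-methyl-5-({2-[(tributylstannyl)methyl]prop-2-enoyl}oxy)hepta-3,6-dien-1-yl]-2-methyloxiran-2-yl]ethaneselenoate
Product: 28 Se-phenyl 2-[(2R,3R)-3-{(2S,3Z)-2-(benzoyloxy)-3-methyl-4-[(2R)-5-oxo-4-[(tributylstannyl)methyl]-2,5-dihydrofuran-2-yl]but-3-en-1-yl}-2-methyloxiran-2-yl]ethaneselenoate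
Conditions: second-generation Hoveyda–Grubbs catalyst (10 mol %), toluene (5 mM), 60 °C, argon sparge
Reagents that add atoms: none
Why: Ring-closing metathesis of an acrylate ester of an allylic alcohol to a butenolide; ruthenium initiates at the monosubstituted C7 vinyl group and closes onto the 1,1-disubstituted acrylate with loss of ethene, while the trisubstituted C4=C5 bond cannot compete because it would give a three-membered ring. The butenolide is formed only now, so its acidic C6–H never meets base.

Step 20
Reactants: 28 Se-phenyl 2-[(2R,3R)-3-{(2S,3Z)-2-(benzoyloxy)-3-methyl-4-[(2R)-5-oxo-4-[(tributylstannyl)methyl]-2,5-dihydrofuran-2-yl]but-3-en-1-yl}-2-methyloxiran-2-yl]ethaneselenoate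
Product: 29 (1R,3S,4Z,6R,7S,10R)-3-(benzoyloxy)-1,10-epoxy-8-oxogermacra-4,11(13)-dien-12,6-olide
Conditions: (Bu3Sn)2 (0.5 equiv), hν (sunlamp, Pyrex), benzene (2 mM), 20 °C
Reagents that add atoms: none
Why: Proposed new method: photolysis of the Sn–Sn bond gives Bu3Sn•, which abstracts the phenylselanyl group of 28; the nucleophilic C8 acyl radical then attacks the electron-poor β-carbon C7 of the butenolide in a 10-exo-trig closure (C11 stays outside the new ring), and the tertiary C11 radical next to the lactone carbonyl loses the tin of C13 by β-scission, which creates C11=C13 and returns Bu3Sn• to the chain, so that no hydride donor is present to intercept the acyl radical before the slow medium-ring closure. The closest known reactions are tin- or silane-mediated macrocyclisations of acyl radicals from Se-phenyl selenoesters onto enoates and enones, and the intermolecular allyl transfer from 2-(stannylmethyl)acrylates to carbon radicals; their combination in a ring-forming step on a butenolide has not been shown. The one new stereocentre, C7, is controlled by C6: the tether leaves C6 through C5, and a transition state with C5 and the incoming C8 on opposite faces of the planar butenolide (the trans-fused arrangement of the natural germacranolides) avoids the eclipsed C5/C8 contact that a cis closure would force on the ten-membered chain. The step needs attack at C7 and not at C4=C5, which the polarity match of an acyl radical with an enoate β-carbon and the unactivated, trisubstituted nature of C4=C5 secure. It also needs closure faster than loss of CO, which ambient temperature (slow decarbonylation of a primary acyl radical) and the folding imposed by the Z-olefin and the trans-epoxide favour. Epoxide and benzoate are spectators because the radical centre is never adjacent to either.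

Step 21
Reactants: 29 (1R,3S,4Z,6R,7S,10R)-3-(benzoyloxy)-1,10-epoxy-8-oxogermacra-4,11(13)-dien-12,6-olide
Product: 30 (1R,3S,4Z,6R,7R,8R,10R)-3-(benzoyloxy)-1,10-epoxy-8-hydroxygermacra-4,11(13)-dien-12,6-olide
Conditions: NaBH4, CeCl3·7H2O, MeOH/THF, −78 °C; 29 used directly after filtration through neutral silica
Reagents that add atoms: none
Why: Luche reduction; CeCl3 in methanol makes the borohydride hard, so the ketone is reduced in preference to the conjugated methylene lactone, and the slightly acidic medium avoids migration of C11=C13 towards C7. Hydride is expected anti to the C7–C11 bond (Felkin-type, from the face of H7), which gives the 8R alcohol cis to C11.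

Step 22
Reactants: 31 angelic acid [(2Z)-2-methylbut-2-enoic acid]
Product: 32 (2Z)-2-methylbut-2-en-1-ol
Conditions: LiAlH4, Et2O, 0 °C
Reagents that add atoms: none
Why: Hydride reduction of the acid to the allylic alcohol at low temperature keeps the Z-geometry.

Step 23
Reactants: 32 (2Z)-2-methylbut-2-en-1-ol
Product: 33 [(2S,3R)-2,3-dimethyloxiran-2-yl]methanol
Conditions: Ti(OiPr)4 (cat.), L-(+)-diisopropyl tartrate, t-BuOOH, 4 Å MS, CH2Cl2, −20 °C
Reagents that add atoms: tert-butyl hydroperoxide CC(C)(C)OO
Why: Sharpless asymmetric epoxidation; L-(+)-tartrate delivers oxygen to the same olefin face as in geraniol and (E)-2-hexenol (2S sense), which for this 2-methyl Z-allylic alcohol gives the (2S,3R)-epoxy alcohol. Syn addition keeps the C3 methyl cis to the carbinol carbon.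

Step 24
Reactants: 33 [(2S,3R)-2,3-dimethyloxiran-2-yl]methanol
Product: 34 (2R,3R)-2,3-dimethyloxirane-2-carboxylic acid
Conditions: RuCl3·xH2O (cat.), NaIO4, CCl4/MeCN/H2O, rt
Reagents that add atoms: water O
Why: Catalytic RuO4 oxidation of a primary epoxy alcohol to the glycidic acid through the aldehyde hydrate; the epoxide is stable, and the C2 descriptor changes to R only through the priority change.

Step 25
Reactants: 30 (1R,3S,4Z,6R,7R,8R,10R)-3-(benzoyloxy)-1,10-epoxy-8-hydroxygermacra-4,11(13)-dien-12,6-olide; 34 (2R,3R)-2,3-dimethyloxirane-2-carboxylic acid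
Product: 36 (1R,3S,4Z,6R,7R,8R,10R)-3-(benzoyloxy)-8-{[(2R,3R)-2,3-dimethyloxirane-2-carbonyl]oxy}-1,10-epoxygermacra-4,11(13)-dien-12,6-olide, via mixed trichlorobenzoic anhydride 35 (not isolated)
Conditions: 34, 2,4,6-trichlorobenzoyl chloride, Et3N, toluene, rt; then 30, DMAP, toluene, rt to 40 °C
Reagents that add atoms: none
Why: Yamaguchi esterification; the mixed anhydride of the hindered glycidic acid acylates the hindered 8-hydroxyl with DMAP, no C–O bond at a stereocentre is broken, and the conditions spare the methylene lactone and both epoxides.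

Compound list

1 | 2-[(tert-butyldimethylsilyl)oxy]acetaldehyde | O=CCO[Si](C)(C)C(C)(C)C | starting material
2 | methyl 2-[bis(2,2,2-trifluoroethoxy)phosphoryl]propanoate | COC(=O)C(C)P(=O)(OCC(F)(F)F)OCC(F)(F)F | starting material
3 | methyl (2Z)-4-[(tert-butyldimethylsilyl)oxy]-2-methylbut-2-enoate | COC(=O)/C(C)=C\CO[Si](C)(C)C(C)(C)C | intermediate
4 | (2Z)-4-[(tert-butyldimethylsilyl)oxy]-2-methylbut-2-en-1-ol | OC/C(C)=C\CO[Si](C)(C)C(C)(C)C | intermediate
5 | (2Z)-4-[(tert-butyldimethylsilyl)oxy]-2-methylbut-2-enal | O=C/C(C)=C\CO[Si](C)(C)C(C)(C)C | intermediate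
6 | 4,4,5,5-tetramethyl-2-(propa-1,2-dien-1-yl)-1,3,2-dioxaborolane | C=C=CB1OC(C)(C)C(C)(C)O1 | starting material
7 | (4S,5Z)-7-[(tert-butyldimethylsilyl)oxy]-5-methylhept-5-en-1-yn-4-ol | C#CC[C@H](O)/C(C)=C\CO[Si](C)(C)C(C)(C)C | intermediate
8 | dilithium alkoxide–acetylide of 7 (not isolated) | [Li]C#CC[C@H](O[Li])/C(C)=C\CO[Si](C)(C)C(C)(C)C | intermediate
9 | (5S,6Z)-8-[(tert-butyldimethylsilyl)oxy]-6-methyloct-6-en-2-yn-5-ol | CC#CC[C@H](O)/C(C)=C\CO[Si](C)(C)C(C)(C)C | intermediate
10 | (E)-alkenylzirconocene chloride of 9 with zirconocene alkoxide (not isolated) | C/C(=C\C[C@H](O[Zr](Cl)(C1C=CC=C1)C1C=CC=C1)/C(C)=C\CO[Si](C)(C)C(C)(C)C)[Zr](Cl)(C1C=CC=C1)C1C=CC=C1 | intermediate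
11 | (2E,5S,6Z)-8-[(tert-butyldimethylsilyl)oxy]-2-iodo-6-methylocta-2,6-dien-5-ol | C/C(I)=C\C[C@H](O)/C(C)=C\CO[Si](C)(C)C(C)(C)C | intermediate
12 | methyl bromoacetate | COC(=O)CBr | starting material
13 | bromo(2-methoxy-2-oxoethyl)zinc (not isolated) | COC(=O)C[Zn]Br | intermediate
14 | methyl (3E,6S,7Z)-9-[(tert-butyldimethylsilyl)oxy]-6-hydroxy-3,7-dimethylnona-3,7-dienoate | COC(=O)C/C(C)=C/C[C@H](O)/C(C)=C\CO[Si](C)(C)C(C)(C)C | intermediate
15 | methyl (3E,6S,7Z)-6-(benzoyloxy)-9-[(tert-butyldimethylsilyl)oxy]-3,7-dimethylnona-3,7-dienoate | COC(=O)C/C(C)=C/C[C@H](OC(=O)c1ccccc1)/C(C)=C\CO[Si](C)(C)C(C)(C)C | intermediate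
16 | methyl 2-[(2R,3R)-3-{(2S,3Z)-2-(benzoyloxy)-5-[(tert-butyldimethylsilyl)oxy]-3-methylpent-3-en-1-yl}-2-methyloxiran-2-yl]acetate | COC(=O)C[C@@]1(C)O[C@@H]1C[C@H](OC(=O)c2ccccc2)/C(C)=C\CO[Si](C)(C)C(C)(C)C | intermediate
17 | methyl 2-[(2R,3R)-3-[(2S,3Z)-2-(benzoyloxy)-5-hydroxy-3-methylpent-3-en-1-yl]-2-methyloxiran-2-yl]acetate | COC(=O)C[C@@]1(C)O[C@@H]1C[C@H](OC(=O)c2ccccc2)/C(C)=C\CO | intermediate
18 | methyl 2-[(2R,3R)-3-[(2S,3Z)-2-(benzoyloxy)-3-methyl-5-oxopent-3-en-1-yl]-2-methyloxiran-2-yl]acetate | COC(=O)C[C@@]1(C)O[C@@H]1C[C@H](OC(=O)c2ccccc2)/C(C)=C\C=O | intermediate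
19 | methyl 2-[(2R,3R)-3-[(2S,3Z,5S)-2-(benzoyloxy)-5-hydroxy-3-methylhepta-3,6-dien-1-yl]-2-methyloxiran-2-yl]acetate | COC(=O)C[C@@]1(C)O[C@@H]1C[C@H](OC(=O)c2ccccc2)/C(C)=C\[C@@H](O)C=C | intermediate
20 | ethyl 2-(bromomethyl)prop-2-enoate | CCOC(=O)C(=C)CBr | starting material
21 | ethyl 2-[(phenylsulfonyl)methyl]prop-2-enoate | CCOC(=O)C(=C)CS(=O)(=O)c1ccccc1 | intermediate
22 | ethyl 2-[(tributylstannyl)methyl]prop-2-enoate | CCOC(=O)C(=C)C[Sn](CCCC)(CCCC)CCCC | intermediate
23 | lithium 2-[(tributylstannyl)methyl]prop-2-enoate | [Li+].[O-]C(=O)C(=C)C[Sn](CCCC)(CCCC)CCCC | intermediate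
24 | 2-[(tributylstannyl)methyl]prop-2-enoic 2,4,6-trichlorobenzoic anhydride (not isolated) | C=C(C[Sn](CCCC)(CCCC)CCCC)C(=O)OC(=O)c1c(Cl)cc(Cl)cc1Cl | intermediate
25 | methyl 2-[(2R,3R)-3-[(2S,3Z,5S)-2-(benzoyloxy)-3-methyl-5-({2-[(tributylstannyl)methyl]prop-2-enoyl}oxy)hepta-3,6-dien-1-yl]-2-methyloxiran-2-yl]acetate | COC(=O)C[C@@]1(C)O[C@@H]1C[C@H](OC(=O)c2ccccc2)/C(C)=C\[C@@H](OC(=O)C(=C)C[Sn](CCCC)(CCCC)CCCC)C=C | intermediate
26 | 2-[(2R,3R)-3-[(2S,3Z,5S)-2-(benzoyloxy)-3-methyl-5-({2-[(tributylstannyl)methyl]prop-2-enoyl}oxy)hepta-3,6-dien-1-yl]-2-methyloxiran-2-yl]acetic acid | OC(=O)C[C@@]1(C)O[C@@H]1C[C@H](OC(=O)c2ccccc2)/C(C)=C\[C@@H](OC(=O)C(=C)C[Sn](CCCC)(CCCC)CCCC)C=C | intermediate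
27 | Se-phenyl 2-[(2R,3R)-3-[(2S,3Z,5S)-2-(benzoyloxy)-3-methyl-5-({2-[(tributylstannyl)methyl]prop-2-enoyl}oxy)hepta-3,6-dien-1-yl]-2-methyloxiran-2-yl]ethaneselenoate | O=C(C[C@@]1(C)O[C@@H]1C[C@H](OC(=O)c2ccccc2)/C(C)=C\[C@@H](OC(=O)C(=C)C[Sn](CCCC)(CCCC)CCCC)C=C)[Se]c3ccccc3 | intermediate
28 | Se-phenyl 2-[(2R,3R)-3-{(2S,3Z)-2-(benzoyloxy)-3-methyl-4-[(2R)-5-oxo-4-[(tributylstannyl)methyl]-2,5-dihydrofuran-2-yl]but-3-en-1-yl}-2-methyloxiran-2-yl]ethaneselenoate (key-step precursor) | CCCC[Sn](CCCC)(CCCC)CC1=C[C@@H](/C=C(/C)[C@@H](OC(=O)c2ccccc2)C[C@H]2O[C@]2(C)CC(=O)[Se]c2ccccc2)OC1=O | intermediate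
29 | (1R,3S,4Z,6R,7S,10R)-3-(benzoyloxy)-1,10-epoxy-8-oxogermacra-4,11(13)-dien-12,6-olide (key-step product) | C=C1C(=O)O[C@@H]2/C=C(/C)[C@@H](OC(=O)c3ccccc3)C[C@H]3O[C@]3(C)CC(=O)[C@@H]12 | intermediate
30 | (1R,3S,4Z,6R,7R,8R,10R)-3-(benzoyloxy)-1,10-epoxy-8-hydroxygermacra-4,11(13)-dien-12,6-olide | C=C1C(=O)O[C@@H]2/C=C(/C)[C@@H](OC(=O)c3ccccc3)C[C@H]3O[C@]3(C)C[C@@H](O)[C@@H]12 | intermediate
31 | angelic acid, (2Z)-2-methylbut-2-enoic acid | C/C=C(/C)C(=O)O | starting material
32 | (2Z)-2-methylbut-2-en-1-ol | C/C=C(/C)CO | intermediate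
33 | [(2S,3R)-2,3-dimethyloxiran-2-yl]methanol | OC[C@]1(C)O[C@@H]1C | intermediate
34 | (2R,3R)-2,3-dimethyloxirane-2-carboxylic acid | OC(=O)[C@]1(C)O[C@@H]1C | intermediate
35 | (2R,3R)-2,3-dimethyloxirane-2-carboxylic 2,4,6-trichlorobenzoic anhydride (not isolated) | O=C(OC(=O)c1c(Cl)cc(Cl)cc1Cl)[C@]2(C)O[C@@H]2C | intermediate
36 | (1R,3S,4Z,6R,7R,8R,10R)-3-(benzoyloxy)-8-{[(2R,3R)-2,3-dimethyloxirane-2-carbonyl]oxy}-1,10-epoxygermacra-4,11(13)-dien-12,6-olide | C=C1C(=O)O[C@@H]2/C=C(/C)[C@@H](OC(=O)c3ccccc3)C[C@H]3O[C@]3(C)C[C@@H](OC(=O)[C@]3(C)O[C@@H]3C)[C@@H]12 | target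

Total step count: 25 (19 in the main line, 3 for salt 23, 3 for acid 34). Longest linear sequence: 19 steps (steps 1–12, 16–21 and 25).

Steps least certain to work

Step 20 (key step). Most likely to go wrong: the ten-membered closure is slow, so loss of CO from the acyl radical (followed by opening of the epoxide next to the new radical) can overtake it. Bu3Sn• can also add to C7 of the substrate and move the tin from C13 to C7, and closure may occur syn to C5 and give the cis-fused lactone. The cause is the strain and entropy of a medium ring and the lack of any hydride donor to rescue intermediates. Fallback, from 19 back to 30, with known reaction types only: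
- 19 would be esterified (Yamaguchi) with 2-{[(tert-butyldimethylsilyl)oxy]methyl}prop-2-enoic acid to the silyloxymethyl acrylate F1.
- Me3SnOH would give the acid F2, (PhSe)2/PBu3 the selenoester F3, and ring-closing metathesis the 3-(silyloxymethyl)butenolide F4.
- Treatment of F4 with (Me3Si)3SiH and AIBN at high dilution is a conventional reductive acyl-radical macrocyclisation onto an enoate. It forms the same C7–C8 bond and should give the saturated keto lactone F5 (both C11 epimers serve).
- Luche reduction would give the alcohol F6 and HF·pyridine the diol F7.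
- Selective mesylation of the primary hydroxyl would give the mesylate F8, and DBU-induced β-elimination would return the route at 30.

Step 19 (ring-closing metathesis). Most likely to go wrong: slow closure onto the hindered, electron-poor 1,1-disubstituted acrylate that carries the bulky stannylmethyl group, deactivation of ruthenium by selenium, and protodestannylation at 60 °C. Fallback, from 19 back to 28, with tin introduced after ring closure:
- 19 would be esterified with 2-(acetoxymethyl)prop-2-enoic acid to the acetoxymethyl acrylate F9.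
- Metathesis, now without tin or selenium, would give the 3-(acetoxymethyl)butenolide F10.
- Palladium-catalysed allylic stannylation with (Bu3Sn)2 and Pd2(dba)3 places tin on the less hindered terminus of the allyl complex and would give the stannylmethyl butenolide F11.
- Esterase hydrolysis of the methyl ester at pH 7 would give the acid F12, and (PhSe)2/PBu3 would give 28.

Step 12 (vinylation). Most likely to go wrong: poor facial selectivity in vinyl transfer to a Z-enal, and 1,4-migration of the C3 benzoyl group to the new zinc alkoxide, which the Z-olefin holds close. Fallback, from 18 back to 19: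
- Addition of trimethylsilylacetylene with Me2Zn and a ProPhenol ligand (a method suited to enals) would give the silylalkynyl carbinol F13.
- Buffered fluoride (Bu4NF, AcOH) would give the alkynyl carbinol F14.
- Semi-hydrogenation over Pd/CaCO3 poisoned with Pb(OAc)2 would give 19.

Step 17 (ester hydrolysis). Most likely to go wrong: competing cleavage of the acrylate or benzoate, attack on the stannylmethyl acrylate at 70 °C, and acid-promoted lactonisation of the β,γ-epoxy acid during work-up. Fallback, from 19 back to 27, with the hydrolysis moved ahead of the tin: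
- 19 would be hydrolysed with Me3SnOH to the hydroxy acid F15.
- (PhSe)2/PBu3 would convert the acid selectively into the hydroxy selenoester F16.
- Acylation of F16 with the mixed anhydride 24 would give 27.

Step 21 (reduction at C8). Most likely to go wrong: hydride delivery to the other face of the carbonyl, because the preferred ring conformation is not known, together with conjugate reduction of the methylene lactone or migration of C11=C13 towards C7. Fallback, from 29 back to 36: the 8-epimeric alcohol F17 would be accepted and esterified with 34 under Mitsunobu conditions (PPh3, diisopropyl azodicarboxylate), which inverts C8 and gives 36 directly.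

Further compounds

F1 | step 20 | methyl 2-[(2R,3R)-3-[(2S,3Z,5S)-2-(benzoyloxy)-5-[(2-{[(tert-butyldimethylsilyl)oxy]methyl}prop-2-enoyl)oxy]-3-methylhepta-3,6-dien-1-yl]-2-methyloxiran-2-yl]acetate | COC(=O)C[C@@]1(C)O[C@@H]1C[C@H](OC(=O)c2ccccc2)/C(C)=C\[C@@H](OC(=O)C(=C)CO[Si](C)(C)C(C)(C)C)C=C
F2 | step 20 | carboxylic acid corresponding to F1 | OC(=O)C[C@@]1(C)O[C@@H]1C[C@H](OC(=O)c2ccccc2)/C(C)=C\[C@@H](OC(=O)C(=C)CO[Si](C)(C)C(C)(C)C)C=C
F3 | step 20 | Se-phenyl selenoester corresponding to F2 | O=C(C[C@@]1(C)O[C@@H]1C[C@H](OC(=O)c2ccccc2)/C(C)=C\[C@@H](OC(=O)C(=C)CO[Si](C)(C)C(C)(C)C)C=C)[Se]c3ccccc3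
F4 | step 20 | Se-phenyl selenoester carrying the 3-{[(tert-butyldimethylsilyl)oxy]methyl}butenolide | CC(C)(C)[Si](C)(C)OCC1=C[C@@H](/C=C(/C)[C@@H](OC(=O)c2ccccc2)C[C@H]2O[C@]2(C)CC(=O)[Se]c2ccccc2)OC1=O
F5 | step 20 | 3-(benzoyloxy)-13-[(tert-butyldimethylsilyl)oxy]-1,10-epoxy-8-oxogermacr-4-en-12,6-olide (C11 epimers) | CC(C)(C)[Si](C)(C)OCC1C(=O)O[C@@H]2/C=C(/C)[C@@H](OC(=O)c3ccccc3)C[C@H]3O[C@]3(C)CC(=O)[C@@H]12
F6 | step 20 | 8-hydroxy compound from F5 (C11 epimers) | CC(C)(C)[Si](C)(C)OCC1C(=O)O[C@@H]2/C=C(/C)[C@@H](OC(=O)c3ccccc3)C[C@H]3O[C@]3(C)C[C@@H](O)[C@@H]12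
F7 | step 20 | 8,13-diol from F6 (C11 epimers) | OCC1C(=O)O[C@@H]2/C=C(/C)[C@@H](OC(=O)c3ccccc3)C[C@H]3O[C@]3(C)C[C@@H](O)[C@@H]12
F8 | step 20 | 13-methanesulfonate of F7 (C11 epimers) | CS(=O)(=O)OCC1C(=O)O[C@@H]2/C=C(/C)[C@@H](OC(=O)c3ccccc3)C[C@H]3O[C@]3(C)C[C@@H](O)[C@@H]12
F9 | step 19 | methyl 2-[(2R,3R)-3-[(2S,3Z,5S)-5-{[2-(acetoxymethyl)prop-2-enoyl]oxy}-2-(benzoyloxy)-3-methylhepta-3,6-dien-1-yl]-2-methyloxiran-2-yl]acetate | COC(=O)C[C@@]1(C)O[C@@H]1C[C@H](OC(=O)c2ccccc2)/C(C)=C\[C@@H](OC(=O)C(=C)COC(C)=O)C=C
F10 | step 19 | methyl ester carrying the 3-(acetoxymethyl)butenolide | CC(=O)OCC1=C[C@@H](/C=C(/C)[C@@H](OC(=O)c2ccccc2)C[C@H]2O[C@]2(C)CC(=O)OC)OC1=O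
F11 | step 19 | methyl ester carrying the 3-[(tributylstannyl)methyl]butenolide | CCCC[Sn](CCCC)(CCCC)CC1=C[C@@H](/C=C(/C)[C@@H](OC(=O)c2ccccc2)C[C@H]2O[C@]2(C)CC(=O)OC)OC1=O
F12 | step 19 | carboxylic acid corresponding to F11 | CCCC[Sn](CCCC)(CCCC)CC1=C[C@@H](/C=C(/C)[C@@H](OC(=O)c2ccccc2)C[C@H]2O[C@]2(C)CC(=O)O)OC1=O
F13 | step 12 | methyl 2-[(2R,3R)-3-[(2S,3Z)-2-(benzoyloxy)-5-hydroxy-3-methyl-7-(trimethylsilyl)hept-3-en-6-yn-1-yl]-2-methyloxiran-2-yl]acetate (C5 arranged as in 19) | COC(=O)C[C@@]1(C)O[C@@H]1C[C@H](OC(=O)c2ccccc2)/C(C)=C\[C@@H](O)C#C[Si](C)(C)C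
F14 | step 12 | methyl 2-[(2R,3R)-3-[(2S,3Z)-2-(benzoyloxy)-5-hydroxy-3-methylhept-3-en-6-yn-1-yl]-2-methyloxiran-2-yl]acetate (C5 arranged as in 19) | COC(=O)C[C@@]1(C)O[C@@H]1C[C@H](OC(=O)c2ccccc2)/C(C)=C\[C@@H](O)C#C
F15 | step 17 | 2-[(2R,3R)-3-[(2S,3Z,5S)-2-(benzoyloxy)-5-hydroxy-3-methylhepta-3,6-dien-1-yl]-2-methyloxiran-2-yl]acetic acid | OC(=O)C[C@@]1(C)O[C@@H]1C[C@H](OC(=O)c2ccccc2)/C(C)=C\[C@@H](O)C=C
F16 | step 17 | Se-phenyl 2-[(2R,3R)-3-[(2S,3Z,5S)-2-(benzoyloxy)-5-hydroxy-3-methylhepta-3,6-dien-1-yl]-2-methyloxiran-2-yl]ethaneselenoate | O=C(C[C@@]1(C)O[C@@H]1C[C@H](OC(=O)c2ccccc2)/C(C)=C\[C@@H](O)C=C)[Se]c3ccccc3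
F17 | step 21 | 8-epimer of 30, (1R,3S,4Z,6R,7R,8S,10R)-3-(benzoyloxy)-1,10-epoxy-8-hydroxygermacra-4,11(13)-dien-12,6-olide | C=C1C(=O)O[C@@H]2/C=C(/C)[C@@H](OC(=O)c3ccccc3)C[C@H]3O[C@]3(C)C[C@H](O)[C@@H]12
A1 | alternative 1 | tert-butyl 2-[(1R,6R)-6-[(tert-butyldimethylsilyl)oxy]-4-methyl-2-oxocyclohex-3-en-1-yl]acetate | CC1=CC(=O)[C@H](CC(=O)OC(C)(C)C)[C@H](O[Si](C)(C)C(C)(C)C)C1
A2 | alternative 1 | triisopropyl{[(1S)-2-methylcyclobut-2-en-1-yl]oxy}silane | CC1=CC[C@@H]1O[Si](C(C)C)(C(C)C)C(C)C
A3 | alternative 1 | cis-anti-cis six-four-four tricyclic photoadduct (cyclobutane C1, C4, C5, C10) | C[C@@]12[C@@H](O[Si](C(C)C)(C(C)C)C(C)C)C[C@@H]1[C@@]3(C)C[C@@H](O[Si](C)(C)C(C)(C)C)[C@@H](CC(=O)OC(C)(C)C)C(=O)[C@H]32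
A4 | alternative 2 | trans-1,6-dialkenyl cyclohex-2-en-1-ol: 4-[(tert-butyldimethylsilyl)oxy]-1-[(1E)-4-[(tert-butyldimethylsilyl)oxy]-1-[(4-methoxybenzyl)oxy]but-1-en-2-yl]-3-methyl-6-(prop-1-en-2-yl)cyclohex-2-en-1-ol | O[C@]1(/C(CCO[Si](C)(C)C(C)(C)C)=C/OCc2ccc(OC)cc2)C=C(C)[C@@H](O[Si](C)(C)C(C)(C)C)C[C@@H]1C(C)=C
A5 | alternative 2 | ten-membered 4Z,1(10)E-dien-6-one with C8 4-methoxybenzyl ether, C3 silyl ether and C7 silyloxyethyl arm | CC(C)(C)[Si](C)(C)OCC[C@H]1C(=O)/C=C(/C)[C@@H](O[Si](C)(C)C(C)(C)C)C/C=C(\C)C[C@H]1OCc2ccc(OC)cc2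
A6 | alternative 3 | N-tert-butylamide of the 6-deoxy 12-oic acid (ring-closed carbocycle with benzoate, epoxide and C8 ester; C11 drawn as one epimer) | C[C@H](C(=O)NC(C)(C)C)[C@H]1C/C=C(/C)[C@@H](OC(=O)c2ccccc2)C[C@H]2O[C@]2(C)C[C@H]1OC(=O)[C@]1(C)O[C@@H]1C
A7 | alternative 3 | 11,13-dihydro target, saturated trans-fused lactone with C11 methyl (C11 drawn as one epimer) | C[C@@H]1C(=O)O[C@@H]2/C=C(/C)[C@@H](OC(=O)c3ccccc3)C[C@H]3O[C@]3(C)C[C@@H](OC(=O)[C@]3(C)O[C@@H]3C)[C@@H]12
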